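The route rests on cutting the C2–C3 bond of the pyranone ring C. C3 is raised to a rhodium carbene, made from an α-diazo ketone on the acetyl carbon of a prenylated phloroacetophenone, and inserts into the C2–H bond of a plain benzyl aryl ether. The step exploits C2 itself: it lies next to the ring-C oxygen O1 and is benzylic to ring B, whose chroman oxygen sits para, so its C–H bond is unusually hydridic. In one operation ring C closes, the C4 ketone is already in place, and a chiral dirhodium carboxylate sets the C2 configuration. The precursor is an open-chain diazo ketone with a prochiral OCH2Ar group.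

Key step: step 6

Remark: 2,2-dimethylchromane-6-carbaldehyde is taken as a purchasable building block.

Step 1
Reactants: 1 2,4,6-trihydroxyacetophenone
Product: 2 1-[2,4,6-trihydroxy-3-(3-methylbut-2-enyl)phenyl]ethanone
Conditions: prenyl bromide (1.0 equiv), DBU (1.1 equiv), THF, 0 °C → rt
Reagents that add atoms: prenyl bromide (1-bromo-3-methylbut-2-ene), CC(C)=CCBr
Why: Base-mediated C-prenylation of a phloroglucinol phenoxide (SN2 at the primary allylic bromide by the soft ring carbon) should give a single regioisomer because the two free ring positions of 1 are equivalent, and one equivalent of bromide limits double and O-alkylation.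

Step 2
Reactants: 2 1-[2,4,6-trihydroxy-3-(3-methylbut-2-enyl)phenyl]ethanone
Product: 3 1-[4,6-bis(tert-butyldimethylsilyloxy)-2-hydroxy-3-(3-methylbut-2-enyl)phenyl]ethanone
Conditions: TBSCl (2.1 equiv), imidazole, DMF, 0 °C
Reagents that add atoms: tert-butyldimethylsilyl chloride, CC(C)(C)[Si](C)(C)Cl
Why: Silyl ether formation with a bulky chlorosilane should take the unchelated 4-hydroxyl first and then the less hindered of the two chelated hydroxyls (C6, flanked by a ring hydrogen), so that the hydroxyl wedged between acetyl and prenyl and hydrogen-bonded to the carbonyl stays free.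

Step 3
Reactants: 4 2,2-dimethylchromane-6-carbaldehyde
Product: 5 (2,2-dimethylchroman-6-yl)methanol
Conditions: NaBH4, MeOH, 0 °C
Reagents that add atoms: none
Why: Hydride reduction of an aromatic aldehyde to the benzylic alcohol is routine and leaves the chroman ether untouched.

Step 4
Reactants: 3 1-[4,6-bis(tert-butyldimethylsilyloxy)-2-hydroxy-3-(3-methylbut-2-enyl)phenyl]ethanone; 5 (2,2-dimethylchroman-6-yl)methanol
Product: 6 1-[4,6-bis(tert-butyldimethylsilyloxy)-2-[(2,2-dimethylchroman-6-yl)methoxy]-3-(3-methylbut-2-enyl)phenyl]ethanone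
Conditions: PPh3, DIAD, THF, 0 °C → rt
Reagents that add atoms: none
Why: In the Mitsunobu etherification the acidic ortho-acylphenol 3 protonates the betaine and displaces the primary benzylic oxyphosphonium in an SN2 step under neutral conditions, which spare the aryl silyl ethers that carbonate bases in DMF would put at risk.

Step 5
Reactants: 6 1-[4,6-bis(tert-butyldimethylsilyloxy)-2-[(2,2-dimethylchroman-6-yl)methoxy]-3-(3-methylbut-2-enyl)phenyl]ethanone
Product: 8 2-diazo-1-[4,6-bis(tert-butyldimethylsilyloxy)-2-[(2,2-dimethylchroman-6-yl)methoxy]-3-(3-methylbut-2-enyl)phenyl]ethanone, via trifluoroacetyl diketone 7 (not isolated)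
Conditions: LiN(SiMe3)2, THF, −78 °C, then CF3CO2CH2CF3; crude 7: MsN3, Et3N, H2O (1 equiv), MeCN, rt
Reagents that add atoms: methanesulfonyl azide, CS(=O)(=O)N=[N+]=[N-] (the two diazo nitrogens); 2,2,2-trifluoroethyl trifluoroacetate, O=C(OCC(F)(F)F)C(F)(F)F (trifluoroacetyl group, present in 7 only)
Why: In this detrifluoroacetylative diazo transfer the kinetic lithium enolate of the methyl ketone is C-acylated at −78 °C, the activated 1,3-diketone 7 accepts the diazo group from the sulfonyl azide and the trifluoroacetyl group leaves as the N-acylsulfonamide, while the hindered amide base touches neither the ether CH2 nor the silyl ethers.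

Step 6
Reactants: 8 2-diazo-1-[4,6-bis(tert-butyldimethylsilyloxy)-2-[(2,2-dimethylchroman-6-yl)methoxy]-3-(3-methylbut-2-enyl)phenyl]ethanone
Product: 10 (2S)-5,7-bis(tert-butyldimethylsilyloxy)-2-(2,2-dimethylchroman-6-yl)-8-(3-methylbut-2-enyl)chroman-4-one, via rhodium carbene 9 (not isolated)
Conditions: Rh2(DOSP)4 (dirhodium tetrakis[N-(4-dodecylphenylsulfonyl)prolinate], 1 mol %) of the handedness that leads to (2S), hexane, rt, slow addition of 8
Reagents that add atoms: none
Why: The diazo ketone loses N2 at dirhodium to give the electrophilic carbene 9 at C3, which inserts into the C2–H bond through a three-centre, hydride-transfer-like transition state with retention at carbon. The closest known reaction type is the dirhodium-carboxylate-catalysed intramolecular C–H insertion of 2-alkoxyaryl α-diazo ketones next to the ether oxygen, which gives chroman-4-ones and is enantioselective with chiral dirhodium prolinates. Ring C closes as a six-membered ring by 1,6-insertion, because the usually preferred 1,5-mode is excluded: the fifth atom is O1, which carries no hydrogen. The C2 centre is set by the catalyst, whose chiral prolinate ligands select one of the two enantiotopic benzylic hydrogens; which catalyst antipode leads to (2S) is to be fixed in a pilot run, both antipodes being available. The step needs C–H insertion to win over oxonium-ylide formation at O1 (followed by [1,2]-benzyl shift) and over attack on the 5-O substituent; the C2–H bond is made hydridic by O1 and the para-oxygenated ring B, O1 is a poor donor because it is conjugated to the acylated ring A and flanked by two ortho substituents, the 5-O silyl ether has no C–H next to oxygen, and a rhodium carboxylate favours insertion where copper catalysts favour ylides. Slow addition in a hydrocarbon solvent should suppress carbene dimerisation and intermolecular cyclopropanation of the prenyl alkene.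

Step 7
Reactants: 10 (2S)-5,7-bis(tert-butyldimethylsilyloxy)-2-(2,2-dimethylchroman-6-yl)-8-(3-methylbut-2-enyl)chroman-4-one
Product: 11 euchrenone a16, (2S)-5,7-dihydroxy-2-(2,2-dimethylchroman-6-yl)-8-(3-methylbut-2-enyl)chroman-4-one
Conditions: Et3N·3HF, THF, 0 °C → rt
Reagents that add atoms: none
Why: Fluoride cleavage of the two aryl silyl ethers in a slightly acidic medium should free both phenols without forming a phenoxide, so that neither base-induced ring opening of the flavanone (which would erase C2) nor acid-induced cyclisation of the prenyl group onto the 7-hydroxyl can occur.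

Compound list
1 | 2,4,6-trihydroxyacetophenone | CC(=O)c1c(O)cc(O)cc1O | starting material
2 | 1-[2,4,6-trihydroxy-3-(3-methylbut-2-enyl)phenyl]ethanone | CC(=O)c1c(O)c(CC=C(C)C)c(O)cc1O | intermediate
3 | 1-[4,6-bis(tert-butyldimethylsilyloxy)-2-hydroxy-3-(3-methylbut-2-enyl)phenyl]ethanone | CC(=O)c1c(O)c(CC=C(C)C)c(O[Si](C)(C)C(C)(C)C)cc1O[Si](C)(C)C(C)(C)C | intermediate
4 | 2,2-dimethylchromane-6-carbaldehyde | O=Cc1ccc2c(c1)CCC(C)(C)O2 | starting material
5 | (2,2-dimethylchroman-6-yl)methanol | OCc1ccc2c(c1)CCC(C)(C)O2 | intermediate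
6 | 1-[4,6-bis(tert-butyldimethylsilyloxy)-2-[(2,2-dimethylchroman-6-yl)methoxy]-3-(3-methylbut-2-enyl)phenyl]ethanone | CC(=O)c1c(OCc2ccc3c(c2)CCC(C)(C)O3)c(CC=C(C)C)c(O[Si](C)(C)C(C)(C)C)cc1O[Si](C)(C)C(C)(C)C | intermediate
7 | 1-[aryl as in 6]-4,4,4-trifluorobutane-1,3-dione (trifluoroacetyl diketone, not isolated) | O=C(CC(=O)C(F)(F)F)c1c(OCc2ccc3c(c2)CCC(C)(C)O3)c(CC=C(C)C)c(O[Si](C)(C)C(C)(C)C)cc1O[Si](C)(C)C(C)(C)C | intermediate
8 | 2-diazo-1-[4,6-bis(tert-butyldimethylsilyloxy)-2-[(2,2-dimethylchroman-6-yl)methoxy]-3-(3-methylbut-2-enyl)phenyl]ethanone | [N-]=[N+]=CC(=O)c1c(OCc2ccc3c(c2)CCC(C)(C)O3)c(CC=C(C)C)c(O[Si](C)(C)C(C)(C)C)cc1O[Si](C)(C)C(C)(C)C | intermediate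
9 | rhodium carbene at the former diazo carbon of 8 (carboxylate ligands and second rhodium omitted, not isolated) | O=C(C=[Rh])c1c(OCc2ccc3c(c2)CCC(C)(C)O3)c(CC=C(C)C)c(O[Si](C)(C)C(C)(C)C)cc1O[Si](C)(C)C(C)(C)C | intermediate
10 | (2S)-5,7-bis(tert-butyldimethylsilyloxy)-2-(2,2-dimethylchroman-6-yl)-8-(3-methylbut-2-enyl)chroman-4-one | CC(C)=CCc1c(O[Si](C)(C)C(C)(C)C)cc(O[Si](C)(C)C(C)(C)C)c2c1O[C@H](c1ccc3c(c1)CCC(C)(C)O3)CC2=O | intermediate
11 | euchrenone a16, (2S)-5,7-dihydroxy-2-(2,2-dimethylchroman-6-yl)-8-(3-methylbut-2-enyl)chroman-4-one | CC(C)=CCc1c(O)cc(O)c2c1O[C@H](c1ccc3c(c1)CCC(C)(C)O3)CC2=O | target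

Total step count: 7. Longest linear sequence: 6 steps (steps 1, 2, 4, 5, 6 and 7, from compound 1).

Steps most likely to fail

Step 6. The carbene may be captured by the lone pair of O1 instead of the C2–H bond (oxonium ylide, then benzyl shift to a benzofuranone), or the catalyst may discriminate the two enantiotopic hydrogens poorly. The fallback closes the same C2–C3 bond by hydride abstraction instead of carbene insertion and sets out from compound 6. Enolate O-acetylation (KN(SiMe3)2, Ac2O, THF, −78 °C) should give the enol acetate 1-[aryl as in 6]vinyl acetate F1. DDQ with 2,6-dichloropyridine, LiClO4 and 4 Å molecular sieves in 1,2-dichloroethane at rt should then remove hydride from the same benzylic ether CH2. The resulting aryl oxocarbenium ion would be trapped by the enol acetate carbon to give the racemic silyl-protected flavanone F2. Preparative chromatography on a chiral stationary phase (cellulose tris(3,5-dimethylphenylcarbamate)) would separate the (2S)-enantiomer from the (2R)-silyl-protected flavanone F3, which is set aside. The fallback comes back to the route at compound 10.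

Step 2. The silylation may fail to distinguish the two chelated hydroxyls, or may go to the more hindered one, which would lead into the 6-prenyl series. The fallback fixes the regiochemistry by a sigmatropic shift and sets out from compound 1. Bis-silylation (TBSCl, imidazole, DMF) of 1, in which the two chelated hydroxyls are equivalent, should give 1-[4,6-bis(tert-butyldimethylsilyloxy)-2-hydroxyphenyl]ethanone F4. O-Allylation with tert-butyl 2-methylbut-3-en-2-yl carbonate and Pd(PPh3)4 in THF at 0 °C should give the 1,1-dimethylallyl aryl ether F5. Aromatic Claisen rearrangement (toluene, 110 °C) then carries the allyl group with inversion to the only free ortho carbon, where it arrives as the 3-methylbut-2-enyl group. The fallback bypasses compound 2 and comes back at compound 3.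

Step 5. The ortho silyl group may migrate from the phenol oxygen to the enolate oxygen, or a silyl ether may be lost in the amine/water medium of the diazo transfer. The fallback avoids the lithium enolate and the diazo transfer and sets out from compound 6. Soft enolisation (TBSOTf, Et3N, CH2Cl2, 0 °C) should give the silyl enol ether F6. NBS in THF at −78 °C should convert it into the α-bromo ketone 2-bromo-1-[aryl as in 6]ethanone F7. N,N'-ditosylhydrazine and DBU in THF at 0 °C (N-alkylation, then loss of two sulfinates) should give the diazo ketone. The fallback comes back at compound 8.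

Further compounds
F1 | step 6 | 1-[4,6-bis(tert-butyldimethylsilyloxy)-2-[(2,2-dimethylchroman-6-yl)methoxy]-3-(3-methylbut-2-enyl)phenyl]vinyl acetate | C=C(OC(C)=O)c1c(OCc2ccc3c(c2)CCC(C)(C)O3)c(CC=C(C)C)c(O[Si](C)(C)C(C)(C)C)cc1O[Si](C)(C)C(C)(C)C
F2 | step 6 | racemic 5,7-bis(tert-butyldimethylsilyloxy)-2-(2,2-dimethylchroman-6-yl)-8-(3-methylbut-2-enyl)chroman-4-one | CC(C)=CCc1c(O[Si](C)(C)C(C)(C)C)cc(O[Si](C)(C)C(C)(C)C)c2c1OC(c1ccc3c(c1)CCC(C)(C)O3)CC2=O
F3 | step 6 | (2R)-5,7-bis(tert-butyldimethylsilyloxy)-2-(2,2-dimethylchroman-6-yl)-8-(3-methylbut-2-enyl)chroman-4-one | CC(C)=CCc1c(O[Si](C)(C)C(C)(C)C)cc(O[Si](C)(C)C(C)(C)C)c2c1O[C@@H](c1ccc3c(c1)CCC(C)(C)O3)CC2=O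
F4 | step 2 | 1-[4,6-bis(tert-butyldimethylsilyloxy)-2-hydroxyphenyl]ethanone | CC(=O)c1c(O)cc(O[Si](C)(C)C(C)(C)C)cc1O[Si](C)(C)C(C)(C)C
F5 | step 2 | 1-[4,6-bis(tert-butyldimethylsilyloxy)-2-(2-methylbut-3-en-2-yloxy)phenyl]ethanone | CC(=O)c1c(OC(C)(C)C=C)cc(O[Si](C)(C)C(C)(C)C)cc1O[Si](C)(C)C(C)(C)C
F6 | step 5 | tert-butyldimethylsilyl enol ether of 6 | C=C(O[Si](C)(C)C(C)(C)C)c1c(OCc2ccc3c(c2)CCC(C)(C)O3)c(CC=C(C)C)c(O[Si](C)(C)C(C)(C)C)cc1O[Si](C)(C)C(C)(C)C
F7 | step 5 | 2-bromo-1-[4,6-bis(tert-butyldimethylsilyloxy)-2-[(2,2-dimethylchroman-6-yl)methoxy]-3-(3-methylbut-2-enyl)phenyl]ethanone | O=C(CBr)c1c(OCc2ccc3c(c2)CCC(C)(C)O3)c(CC=C(C)C)c(O[Si](C)(C)C(C)(C)C)cc1O[Si](C)(C)C(C)(C)C
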